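Readings and results were generated by integration on assumed constants; the scatter is artificial.

Whatever is charged stays in the flask, so substrate, target and anything I could not read must add up to the charge. I was asked for the final target in oak, birch, cedar and ash, with north and east as the runs so far:

| flask | substrate | temperature | remark | time |
|---|---|---|---|---|
| north | 0.0067 M | −9 °C | run made earlier |  |
| east | 0.015 M | 16 °C | run made earlier |  |
| oak | 0.010 M | 25 °C |  | 15 min |
| birch | 0.010 M | 10 °C |  | 15 min |
| cedar | 0.010 M | −20 °C |  | 15 min |
| ash | 0.010 M | −5 °C |  | 15 min |

- north (time / min: target / %, substrate / %): 15.0: 16.1, 76.3; 25.0: 27.7, 65.5; 40.0: 39.5, 53.6; 50.0: 45.0, 44.9; 60.0: 50.1, 37.2; 80.0: 58.1, 27.3; 120: 67.5, 13.6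
- east (time / min: target / %, substrate / %): 4.00: 58.7, 23.6; 8.00: 72.2, 9.2; 12.0: 78.0, 4.3; 15.0: 77.0, 2.2; 20.0: 77.2, 2.1; 25.0: 77.1, 1.9; 30.0: 74.9, 0.4

(each reading ± 1 percentage point)

* the flask with the highest amount of target, in percent of the substrate charged ("all alike" if they lie within 1.5 percentage points) (oak / birch / cedar / ash / all alike)
* final target, as a percentage of the substrate charged, in oak
* final target, as a percentage of the substrate charged, in birch
* final target, as a percentage of the substrate charged, in cedar
* final target, as a percentage of the substrate charged, in ash



At 12.0 min in the east run, substrate and target left a gap of 17.7 %. At 120 min in the north run the gap was 18.9 %. So something unread held material in both runs.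

The east plateau then mattered more to me. I named a tail life, the elapsed time divided by the natural logarithm of the ratio by which c(target) falls once substrate is low, an apparent first-order lifetime. From 12.0 min to 30.0 min in the east run it was 444 min. That rests on a fall of 3.1 percentage points against a scatter of 1 point, so it is a rough reading. I set it on a ladder with the substrate lives, reckoned the same way:

| Rung | Time | Reading beside it |
|---|---|---|
| substrate life, east | 4.25 min | substrate 4.3 % at 12.0 min |
| asked time | 15 min | the flasks are read |
| substrate life, north | 60.9 min | substrate 13.6 % at 120 min |
| target tail life, east | 444 min | target 74.9 % at 30.0 min |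

The tail was the slowest rung.

The forecast gave oak as highest, with 77 % in oak, 72 % in birch, 4.5 % in cedar and 27 % in ash. Its ground for the target was "The target looks stable". My own reckoning asked what tail life would bring the forecast's oak figure down to its birch figure over the asked time, and the answer was 223 min. That is about half the east tail. The substrate life had shortened 14.3 times from north to east, two runs that differ in charge as well as temperature, and oak is hotter than east, so I held the call as close.

The flasks gave 68.4 % in oak, 71.8 % in birch, 4.08 % in cedar and 27.1 % in ash, with birch highest.

    substrate ⇌ intermediate A (K = 0.496, k = 0.185 min⁻¹, Ea = 80.0 kJ mol⁻¹, ΔH = −44.0 kJ mol⁻¹)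
    target → over-reaction product (k = 0.0280 min⁻¹, Ea = 94.0 kJ mol⁻¹)
    substrate ⇌ intermediate B (K = 0.340, k = 0.0557 min⁻¹, Ea = 93.0 kJ mol⁻¹, ΔH = −33.0 kJ mol⁻¹)
    substrate → target (k = 0.750 min⁻¹, Ea = 78.0 kJ mol⁻¹)
    (constants at 25 °C)

Reckoned from the asked time to 150 min, the tail life in oak was 36.0 min, shorter than the 223 min, and target in oak fell from 78.0 % at 7.50 min to 68.4 % at 15.0 min. The same reckoning in birch, where substrate 8.32 % and intermediate A 13.5 % still stood at the asked time, gave 695 min, longer than the 223 min, and at the asked time target in birch was still being made faster than it was used up, each step taken net, by a factor of 4.38.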